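The seven-membered ring (C5, C6, C7, C8, C9, C10, C1; daucane numbering, C1 = quaternary fusion carbon, C6 = ester carbinol, C8=C9 = olefin) is disconnected at C7–C8 and C10–C1. With C6 as an enol ether the ring is a 1,4-cycloheptadiene, the Cope product of a cis-divinylcyclopropane: a rhodium vinylcarbenoid (C8–C10) cyclopropanates the C6=C7 olefin of a 2-siloxydiene built on the five-membered ring, and the adduct rearranges at once, closing the ring and creating quaternary C1 next to the intact C4 carbinol. The diene comes from (S)-terpinen-4-ol by ozonolysis and aldol ring contraction, which preserves that carbinol stereocentre.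

Key step: step 7

Numbering used below: C1 (quaternary, CH3), C2, C3, C4 (carbinol, isopropyl), C5 (fusion CH) form the five-membered ring; C6 (oxygenated), C7 (CH2), C8 (CH3), C9, C10 (CH2) complete the seven-membered ring.
Assumption: (S)-(+)-terpinen-4-ol of high enantiomeric purity, methyl but-3-enoate, 4-methoxybenzoyl chloride and Rh2(S-DOSP)4 (dirhodium tetrakis[(S)-N-(4-dodecylphenylsulfonyl)prolinate]) are taken as commercial.

Step 1
Reactants: 1 (S)-(+)-terpinen-4-ol
Product: 2 (3S)-3-hydroxy-6-oxo-3-(propan-2-yl)heptanal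
Conditions: O3, CH2Cl2/MeOH, −78 °C; then Me2S, −78 °C → rt
Reagents that add atoms: ozone, [O-][O+]=O
Why: Ozonolysis with reductive work-up cleaves the only C=C bond to the keto aldehyde and does not touch the carbinol stereocentre (future C4).

Step 2
Reactants: 2 (3S)-3-hydroxy-6-oxo-3-(propan-2-yl)heptanal
Product: 3 (5R)-5-hydroxy-2-methyl-5-(propan-2-yl)cyclopent-1-ene-1-carbaldehyde
Conditions: piperidine, AcOH (20 mol % each), toluene, rt → 40 °C
Reagents that add atoms: none
Why: Enamine-mediated intramolecular aldol condensation (aldehyde α-carbon onto the methyl ketone) should give the cyclopentene carbaldehyde, as in the ring contraction of related terpene keto aldehydes; the buffered amine salt is chosen to keep the tertiary β-hydroxyl in place.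

Step 3
Reactants: 3 (5R)-5-hydroxy-2-methyl-5-(propan-2-yl)cyclopent-1-ene-1-carbaldehyde
Product: 4 (1R)-2-(1-hydroxyethyl)-3-methyl-1-(propan-2-yl)cyclopent-2-en-1-ol (both epimers at the new carbinol)
Conditions: MeMgBr (2.5 equiv), THF, −78 → 0 °C; aq. NH4Cl
Reagents that add atoms: methylmagnesium bromide, C[Mg]Br
Why: Grignard 1,2-addition to the enal (after deprotonation of the tertiary hydroxyl) installs C7; the new carbinol centre is oxidised in step 4, so its configuration does not matter.

Step 4
Reactants: 4 (1R)-2-(1-hydroxyethyl)-3-methyl-1-(propan-2-yl)cyclopent-2-en-1-ol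
Product: 5 1-[(5R)-5-hydroxy-2-methyl-5-(propan-2-yl)cyclopent-1-en-1-yl]ethan-1-one
Conditions: Dess–Martin periodinane, pyridine, CH2Cl2, 0 °C → rt
Reagents that add atoms: none
Why: Dess–Martin oxidation converts the secondary allylic alcohol to the enone, the tertiary alcohol cannot be oxidised, and pyridine buffers the acid-sensitive tertiary allylic carbinol.

Step 5
Reactants: 5 1-[(5R)-5-hydroxy-2-methyl-5-(propan-2-yl)cyclopent-1-en-1-yl]ethan-1-one
Product: 6 triethyl({1-[(5R)-2-methyl-5-(propan-2-yl)-5-(triethylsilyloxy)cyclopent-1-en-1-yl]ethenyl}oxy)silane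
Conditions: Et3SiOTf (2.5 equiv), Et3N (4 equiv), CH2Cl2, −78 → 0 °C
Reagents that add atoms: triethylsilyl trifluoromethanesulfonate, CC[Si](CC)(CC)OS(=O)(=O)C(F)(F)F
Why: Soft enolisation of the methyl ketone at its only α-position gives the cross-conjugated 2-siloxydiene, and the same reagent silylates the tertiary alcohol, removing the O–H bond a rhodium carbenoid would attack.

Step 6
Reactants: 7 methyl but-3-enoate
Product: 8 methyl 2-diazobut-3-enoate
Conditions: 4-acetamidobenzenesulfonyl azide, DBU, MeCN, 0 °C; used at once as a cold hexane solution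
Reagents that add atoms: 4-acetamidobenzenesulfonyl azide, CC(=O)Nc1ccc(cc1)S(=O)(=O)N=[N+]=[N-]
Why: Regitz diazo transfer to the doubly activated methylene (allylic and α to the ester) gives the vinyldiazoacetate, which is kept cold because it slowly cyclises to a pyrazole.

Step 7
Reactants: 6 triethyl({1-[(5R)-2-methyl-5-(propan-2-yl)-5-(triethylsilyloxy)cyclopent-1-en-1-yl]ethenyl}oxy)silane; 8 methyl 2-diazobut-3-enoate
Product: 10 methyl (3R,8aR)-8a-methyl-3-(propan-2-yl)-3,4-bis(triethylsilyloxy)-1,2,3,5,8,8a-hexahydroazulene-6-carboxylate, via cis-divinylcyclopropane 9 (not isolated)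
Conditions: Rh2(S-DOSP)4 (1 mol %), hexanes, slow addition of 8 at −26 °C → rt; then 70 °C
Reagents that add atoms: none
Why: Rh2(S-DOSP)4 decomposes 8 to a donor/acceptor vinylcarbenoid whose carbenoid carbon (C8) adds across the electron-rich terminal enol-ether olefin C6=C7 of 6 (bonds C7–C8 and C6–C8), and the resulting cis-divinylcyclopropane 9 undergoes a Cope rearrangement through a boat transition state that forms C10–C1 and cleaves C6–C8. The closest known reaction type is the tandem cyclopropanation/Cope rearrangement (formal [4+3] cycloaddition) of vinyldiazoacetates with 2-siloxy-1,3-dienes under dirhodium tetracarboxylate catalysis. The seven-membered ring is closed in the [3,3] step by a four-atom enlargement of the cyclopropane, the vinyl terminus C10 bonding to the tetrasubstituted cyclopentene carbon C1, so that the existing five-membered ring becomes fused at C1–C5. The single new stereocentre, quaternary C1, follows stereospecifically from the configuration of 9, which is set by reagent control: the S-configured prolinate catalyst is the antipode that the empirical face-selection model of these catalysts assigns to the required face of C6=C7, and the boat then places C10 on the isopropyl face so that the C1 methyl is cis to the C4 oxygen. The step needs site selectivity for C6=C7 over the tetrasubstituted C5=C1 olefin (siloxy activation, terminal position), attack at the carbenoid carbon instead of the vinyl terminus (hydrocarbon solvent, donating prolinate ligands), cis-divinyl geometry (inherent to donor/acceptor carbenoids) and no O–H insertion (C4 oxygen silylated). Warming is planned because the C1 methyl must occupy the inside position of the boat.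

Step 8
Reactants: 10 methyl (3R,8aR)-8a-methyl-3-(propan-2-yl)-3,4-bis(triethylsilyloxy)-1,2,3,5,8,8a-hexahydroazulene-6-carboxylate
Product: 11 [(3R,8aR)-8a-methyl-3-(propan-2-yl)-3,4-bis(triethylsilyloxy)-1,2,3,5,8,8a-hexahydroazulen-6-yl]methanol
Conditions: i-Bu2AlH (2.5 equiv), CH2Cl2, −78 °C; aq. potassium sodium tartrate
Reagents that add atoms: none
Why: 1,2-Reduction of the α,β-unsaturated ester by the aluminium hydride should give the allylic alcohol, the silyl ether and silyl enol ether being inert to it.

Step 9
Reactants: 11 [(3R,8aR)-8a-methyl-3-(propan-2-yl)-3,4-bis(triethylsilyloxy)-1,2,3,5,8,8a-hexahydroazulen-6-yl]methanol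
Product: 13 (3R,8aR)-6,8a-dimethyl-3-(propan-2-yl)-3,4-bis(triethylsilyloxy)-1,2,3,5,8,8a-hexahydroazulene, via allylic mesylate 12 (not isolated)
Conditions: MsCl, Et3N, CH2Cl2, −40 °C; then LiEt3BH, THF, −40 → 0 °C
Reagents that add atoms: methanesulfonyl chloride, CS(=O)(=O)Cl (its atoms stay only in 12)
Why: Hydride displaces the primary allylic sulfonate in an SN2 reaction (deoxygenation of an allylic alcohol through its sulfonate), turning the former ester carbon into the C8 methyl group without moving the C8=C9 double bond.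

Step 10
Reactants: 13 (3R,8aR)-6,8a-dimethyl-3-(propan-2-yl)-3,4-bis(triethylsilyloxy)-1,2,3,5,8,8a-hexahydroazulene
Product: 14 (3R,3aR,8aR)-3-hydroxy-6,8a-dimethyl-3-(propan-2-yl)-2,3,3a,5,8,8a-hexahydroazulen-4(1H)-one
Conditions: HF·pyridine, pyridine, THF, 0 °C → rt
Reagents that add atoms: none
Why: Fluoride-assisted protodesilylation cleaves the enol ether first, so C5 is protonated while the bottom face is still covered by the C4 silyloxy group and the angular methyl, which should give the trans-fused ketone (also expected to be the more stable epimer, C6 anti to the isopropyl group) before the tertiary silyl ether falls under the same buffered conditions that spare the β,γ-unsaturated ketone.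

Step 11
Reactants: 14 (3R,3aR,8aR)-3-hydroxy-6,8a-dimethyl-3-(propan-2-yl)-2,3,3a,5,8,8a-hexahydroazulen-4(1H)-one
Product: 15 jaeschkeanadiol, (3R,3aS,4S,8aR)-6,8a-dimethyl-3-(propan-2-yl)-1,2,3,3a,4,5,8,8a-octahydroazulene-3,4-diol
Conditions: Me4NBH(OAc)3, MeCN/AcOH (1:1), −30 °C
Reagents that add atoms: none
Why: Evans–Saksena reduction: the C4 hydroxyl exchanges onto boron and delivers hydride intramolecularly to the face of the C6 carbonyl on which it sits, so the new C6 hydroxyl should appear on the opposite face (1,3-anti), as required.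

Step 12
Reactants: 15 jaeschkeanadiol; 16 4-methoxybenzoyl chloride
Product: 17 fertidin, [(3R,3aS,4S,8aR)-3-hydroxy-6,8a-dimethyl-3-(propan-2-yl)-1,2,3,3a,4,5,8,8a-octahydroazulen-4-yl] 4-methoxybenzoate
Conditions: DMAP, Et3N, CH2Cl2, 0 °C → rt
Reagents that add atoms: none
Why: DMAP-catalysed acylation should esterify the secondary C6 hydroxyl only, the tertiary C4 hydroxyl being too hindered to react.

Compound list
1 | (S)-(+)-terpinen-4-ol, (1S)-4-methyl-1-(propan-2-yl)cyclohex-3-en-1-ol | CC1=CC[C@](O)(C(C)C)CC1 | starting material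
2 | (3S)-3-hydroxy-6-oxo-3-(propan-2-yl)heptanal | O=CC[C@](O)(C(C)C)CCC(C)=O | intermediate
3 | (5R)-5-hydroxy-2-methyl-5-(propan-2-yl)cyclopent-1-ene-1-carbaldehyde | O=CC1=C(C)CC[C@@]1(O)C(C)C | intermediate
4 | (1R)-2-(1-hydroxyethyl)-3-methyl-1-(propan-2-yl)cyclopent-2-en-1-ol (both side-chain epimers) | CC(O)C1=C(C)CC[C@@]1(O)C(C)C | intermediate
5 | 1-[(5R)-5-hydroxy-2-methyl-5-(propan-2-yl)cyclopent-1-en-1-yl]ethan-1-one | CC(=O)C1=C(C)CC[C@@]1(O)C(C)C | intermediate
6 | triethyl({1-[(5R)-2-methyl-5-(propan-2-yl)-5-(triethylsilyloxy)cyclopent-1-en-1-yl]ethenyl}oxy)silane | C=C(O[Si](CC)(CC)CC)C1=C(C)CC[C@@]1(O[Si](CC)(CC)CC)C(C)C | intermediate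
7 | methyl but-3-enoate | COC(=O)CC=C | starting material
8 | methyl 2-diazobut-3-enoate | COC(=O)C(=[N+]=[N-])C=C | intermediate
9 | methyl (1S,2R)-1-ethenyl-2-[(5R)-2-methyl-5-(propan-2-yl)-5-(triethylsilyloxy)cyclopent-1-en-1-yl]-2-(triethylsilyloxy)cyclopropane-1-carboxylate (ethenyl and cyclopentenyl cis) | COC(=O)[C@]1(C=C)C[C@@]1(O[Si](CC)(CC)CC)C2=C(C)CC[C@@]2(O[Si](CC)(CC)CC)C(C)C | intermediate (not isolated)
10 | methyl (3R,8aR)-8a-methyl-3-(propan-2-yl)-3,4-bis(triethylsilyloxy)-1,2,3,5,8,8a-hexahydroazulene-6-carboxylate | COC(=O)C1=CC[C@@]2(C)CC[C@@](O[Si](CC)(CC)CC)(C(C)C)C2=C(O[Si](CC)(CC)CC)C1 | intermediate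
11 | [(3R,8aR)-8a-methyl-3-(propan-2-yl)-3,4-bis(triethylsilyloxy)-1,2,3,5,8,8a-hexahydroazulen-6-yl]methanol | OCC1=CC[C@@]2(C)CC[C@@](O[Si](CC)(CC)CC)(C(C)C)C2=C(O[Si](CC)(CC)CC)C1 | intermediate
12 | [(3R,8aR)-8a-methyl-3-(propan-2-yl)-3,4-bis(triethylsilyloxy)-1,2,3,5,8,8a-hexahydroazulen-6-yl]methyl methanesulfonate | CS(=O)(=O)OCC1=CC[C@@]2(C)CC[C@@](O[Si](CC)(CC)CC)(C(C)C)C2=C(O[Si](CC)(CC)CC)C1 | intermediate (not isolated)
13 | (3R,8aR)-6,8a-dimethyl-3-(propan-2-yl)-3,4-bis(triethylsilyloxy)-1,2,3,5,8,8a-hexahydroazulene | CC1=CC[C@@]2(C)CC[C@@](O[Si](CC)(CC)CC)(C(C)C)C2=C(O[Si](CC)(CC)CC)C1 | intermediate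
14 | (3R,3aR,8aR)-3-hydroxy-6,8a-dimethyl-3-(propan-2-yl)-2,3,3a,5,8,8a-hexahydroazulen-4(1H)-one (trans-fused) | CC1=CC[C@@]2(C)CC[C@@](O)(C(C)C)[C@@H]2C(=O)C1 | intermediate
15 | jaeschkeanadiol, (3R,3aS,4S,8aR)-6,8a-dimethyl-3-(propan-2-yl)-1,2,3,3a,4,5,8,8a-octahydroazulene-3,4-diol | CC1=CC[C@@]2(C)CC[C@@](O)(C(C)C)[C@@H]2[C@@H](O)C1 | intermediate
16 | 4-methoxybenzoyl chloride | COc1ccc(cc1)C(Cl)=O | starting material
17 | fertidin, [(3R,3aS,4S,8aR)-3-hydroxy-6,8a-dimethyl-3-(propan-2-yl)-1,2,3,3a,4,5,8,8a-octahydroazulen-4-yl] 4-methoxybenzoate | COc1ccc(C(=O)O[C@H]2CC(C)=CC[C@@]3(C)CC[C@@](O)(C(C)C)[C@H]23)cc1 | target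

Total step count: 12. Longest linear sequence: 11 steps (steps 1–5 and 7–12).

Steps most likely to fail

1. Step 7. The face of C6=C7 is chosen by the catalyst alone, against a possibly opposing bias of the C4 stereocentre. The Cope step of the wanted isomer is also the slower one (C1 methyl inside the boat, isopropyl group facing the incoming vinyl group). The donor–acceptor cyclopropane may therefore open and re-close before it rearranges, or the unsubstituted vinylcarbenoid may be attacked at its terminus; either erodes yield and C1 configuration. The fallback replaces vinylcarbene transfer by methylene transfer to a preformed triene; it sets out from 3 and comes back at 13, so that steps 3 to 9 are not needed. Enal 3 is treated with CH3CH=CHCH2MgCl (γ-attack) to give the branched homoallylic alcohol F1, which Dess–Martin periodinane oxidises to the β,γ-unsaturated ketone F2. Et3SiOTf/Et3N enolises F2 at its doubly activated methine and silylates the tertiary alcohol, giving the E-configured bis-silyl triene F3 (siloxy group cis to the methyl group). Et2Zn/CH2I2 then cyclopropanates the enol-ether olefin, the most electron-rich of the three, to the siloxy cis-divinylcyclopropane F4. On warming, F4 undergoes the same Cope rearrangement and gives 13 with the C8 methyl already in place. The bonds C7–C8 and C10–C1 are again formed in one operation. The price is that the cyclopropanation face is controlled only by the substrate, so the C1 epimers would be separated at 13. This fallback answers a chemical failure of the carbenoid step rather than a stereochemical one.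

2. Step 10. Protonation of C5 may occur on the wrong face, since the two faces differ little. The product cannot be equilibrated afterwards, because acid or base would move the C8=C9 double bond into conjugation with the C6 ketone or eliminate the tertiary hydroxyl. The fallback fixes C5 at an aldehyde stage, before the seven-membered ring exists, and closes the ring by metathesis; it sets out from 3 and comes back at 14. CH2=CHCH2MgBr adds to 3 to give the allyl carbinol F5. Its dipotassium alkoxide (KH, 18-crown-6, THF) undergoes an anionic oxy-Cope rearrangement that forms C10–C1 and, after protonation, gives the β-hydroxy aldehyde F6. C5 in F6 is an epimerisable aldehyde α-centre and should settle with the formyl group trans to both the isopropyl and the allyl group; the C1 epimers would be separated here. CH2=C(CH3)CH2MgCl then gives the diene diol F7, and ring-closing metathesis with the second-generation Grubbs catalyst forms the C8=C9 bond to give the bicyclic diol F8 as a C6 epimer mixture. Dess–Martin oxidation of F8 converges on ketone 14 under non-epimerising conditions.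

3. Step 11. The hindered tertiary hydroxyl may exchange onto boron too slowly, so that hydride is delivered externally and to the other face of C6. The fallback uses steric control and then inverts C6 in the esterification; it sets out from 14 and comes back at 17, replacing steps 11 and 12. LiB(s-Bu)3H should attack 14 from the face opposite the angular methyl and give the 6-epimeric diol F9. Mitsunobu esterification of F9 with 4-methoxybenzoic acid (PPh3, DIAD, THF) proceeds with inversion at C6 and leaves the tertiary hydroxyl untouched, giving 17 directly.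

Further compounds
F1 | step 7 | (1R)-2-(1-hydroxy-2-methylbut-3-en-1-yl)-3-methyl-1-(propan-2-yl)cyclopent-2-en-1-ol (side-chain diastereomers) | C=CC(C)C(O)C1=C(C)CC[C@@]1(O)C(C)C
F2 | step 7 | 1-[(5R)-5-hydroxy-2-methyl-5-(propan-2-yl)cyclopent-1-en-1-yl]-2-methylbut-3-en-1-one | C=CC(C)C(=O)C1=C(C)CC[C@@]1(O)C(C)C
F3 | step 7 | triethyl({(1E)-2-methyl-1-[(5R)-2-methyl-5-(propan-2-yl)-5-(triethylsilyloxy)cyclopent-1-en-1-yl]buta-1,3-dien-1-yl}oxy)silane | C=C/C(C)=C(O[Si](CC)(CC)CC)\C1=C(C)CC[C@@]1(O[Si](CC)(CC)CC)C(C)C
F4 | step 7 | triethyl({(1S,2R)-2-ethenyl-2-methyl-1-[(5R)-2-methyl-5-(propan-2-yl)-5-(triethylsilyloxy)cyclopent-1-en-1-yl]cyclopropyl}oxy)silane | C[C@]1(C=C)C[C@@]1(O[Si](CC)(CC)CC)C2=C(C)CC[C@@]2(O[Si](CC)(CC)CC)C(C)C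
F5 | step 10 | (1R)-2-(1-hydroxybut-3-en-1-yl)-3-methyl-1-(propan-2-yl)cyclopent-2-en-1-ol (both carbinol epimers) | C=CCC(O)C1=C(C)CC[C@@]1(O)C(C)C
F6 | step 10 | (1R,2R,5R)-5-hydroxy-2-methyl-5-(propan-2-yl)-2-(prop-2-en-1-yl)cyclopentane-1-carbaldehyde | C=CC[C@@]1(C)CC[C@@](O)(C(C)C)[C@@H]1C=O
F7 | step 10 | (1R,2S,3R)-2-(1-hydroxy-3-methylbut-3-en-1-yl)-3-methyl-1-(propan-2-yl)-3-(prop-2-en-1-yl)cyclopentan-1-ol (both carbinol epimers) | C=CC[C@@]1(C)CC[C@@](O)(C(C)C)[C@@H]1C(O)CC(C)=C
F8 | step 10 | (3R,3aS,8aR)-6,8a-dimethyl-3-(propan-2-yl)-1,2,3,3a,4,5,8,8a-octahydroazulene-3,4-diol (both epimers at C4 of the azulene) | CC1=CC[C@@]2(C)CC[C@@](O)(C(C)C)[C@@H]2C(O)C1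
F9 | step 11 | (3R,3aS,4R,8aR)-6,8a-dimethyl-3-(propan-2-yl)-1,2,3,3a,4,5,8,8a-octahydroazulene-3,4-diol (6-epi-jaeschkeanadiol) | CC1=CC[C@@]2(C)CC[C@@](O)(C(C)C)[C@@H]2[C@H](O)C1
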